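**Retrosynthetic overview**
Numbering: piperidine N1, C2 (CH3), C3 (OH), C4, C5, C6; side chain on C6 is C1'–C16' with hydroxyls at C4' and C15'.
Key disconnection C3'–C4': lithiation–borylation–oxidation joins carbamate fragment A (C4'–C16') to the primary boronic ester of the finished piperidine, fragment B (ring plus C1'–C3'), forming the bond, setting C4' and delivering its hydroxyl in one operation.
Enabling feature: C4' is a secondary carbinol flanked only by unbranched CH2 groups (C3', C5'), so its own oxygen, as a carbamate, can first acidify C4'–H and then leave, while C3' is a primary CH2 three bonds from ring carbon C6 that can carry boron; no other stereocentre or acidic site lies within three bonds.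
Fragment A: (S)-propylene oxide (C15') plus a C10 Grignard reagent, hydroboration, carbamoylation. Fragment B: D-alaninol (C2), Felkin–Anh acetylide addition (C3), hydrogenative lactamisation closing the piperidine ring (the only ring, N1–C6 bond), N-acyliminium allylation (C6, 2,6-cis), hydroboration.
End game: one acidic global deprotection (Boc and two silyl ethers).

Key step: step 14

**Step 1**
Reactants: 1 10-bromodec-1-ene; 2 (S)-propylene oxide
Product: 4 (S)-tridec-12-en-2-ol, via dec-9-en-1-ylmagnesium bromide 3 (not isolated)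
Conditions: Mg, THF, rt; then CuI (5 mol %), 2, −30 °C → 0 °C; H2O quench
Reagents that add atoms: none
Why: Copper-catalysed SN2 opening of the terminal epoxide by the Grignard reagent occurs at the unsubstituted carbon, so the C15' stereocentre comes unchanged from the chiral pool.

**Step 2**
Reactants: 4 (S)-tridec-12-en-2-ol
Product: 5 (S)-tert-butyldimethyl(tridec-12-en-2-yloxy)silane
Conditions: TBSCl, imidazole, DMF, rt
Reagents that add atoms: tert-butyldimethylsilyl chloride CC(C)(C)[Si](C)(C)Cl
Why: Standard silyl ether formation on a secondary alcohol, with no stereocentre touched.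

**Step 3**
Reactants: 5 (S)-tert-butyldimethyl(tridec-12-en-2-yloxy)silane
Product: 7 (S)-12-[(tert-butyldimethylsilyl)oxy]tridecan-1-ol, via B-alkyl-9-BBN adduct 6 (not isolated)
Conditions: 9-BBN, THF, 0 °C → rt; then 3 M aq NaOH, 30% aq H2O2, 0 °C → rt
Reagents that add atoms: hydrogen peroxide OO
Why: Anti-Markovnikov hydroboration–oxidation with the bulky 9-BBN places oxygen on the terminal carbon (the future C4'), and the silyl ether is inert to alkaline peroxide.

**Step 4**
Reactants: 7 (S)-12-[(tert-butyldimethylsilyl)oxy]tridecan-1-ol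
Product: 8 (S)-12-[(tert-butyldimethylsilyl)oxy]tridecyl N,N-diisopropylcarbamate
Conditions: iPr2NC(O)Cl, Et3N, CH2Cl2, reflux
Reagents that add atoms: N,N-diisopropylcarbamoyl chloride CC(C)N(C(C)C)C(=O)Cl
Why: O-Carbamoylation of the primary alcohol installs the hindered carbamate that later directs lithiation and acts as leaving group, while the secondary silyl ether is unaffected.

**Step 5**
Reactants: 9 D-alaninol ((R)-2-aminopropan-1-ol)
Product: 10 (R)-2-(dibenzylamino)propan-1-ol
Conditions: BnBr, K2CO3, EtOH, reflux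
Reagents that add atoms: benzyl bromide BrCc1ccccc1
Why: Double N-alkylation (SN2) of the primary amine, which is far more nucleophilic than the hydroxyl; the C2 stereocentre of the chiral pool is not involved.

**Step 6**
Reactants: 10 (R)-2-(dibenzylamino)propan-1-ol
Product: 11 (R)-2-(dibenzylamino)propanal
Conditions: (COCl)2, DMSO, CH2Cl2, −78 °C; Et3N, −78 °C → 0 °C; used crude at once
Reagents that add atoms: none
Why: Swern oxidation at low temperature should give the configurationally labile α-(dibenzylamino) aldehyde without racemisation, provided it is used immediately without chromatography.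

**Step 7**
Reactants: 11 (R)-2-(dibenzylamino)propanal; 12 ethyl propiolate
Product: 14 ethyl (4S,5R)-5-(dibenzylamino)-4-hydroxyhex-2-ynoate, via ethyl 3-lithiopropiolate 13 (not isolated)
Conditions: 12, LiN(SiMe3)2, THF, −78 °C; then 11, −78 °C; AcOH quench at −78 °C
Reagents that add atoms: none
Why: 1,2-Addition of the lithium acetylide under Felkin–Anh (non-chelation) control, with the bulky non-chelating NBn2 group anti to the incoming nucleophile, should set C3 (4S in 14) anti to the C2 nitrogen.

**Step 8**
Reactants: 14 ethyl (4S,5R)-5-(dibenzylamino)-4-hydroxyhex-2-ynoate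
Product: 15 ethyl (4S,5R)-4-[(tert-butyldimethylsilyl)oxy]-5-(dibenzylamino)hex-2-ynoate
Conditions: TBSOTf, 2,6-lutidine, CH2Cl2, 0 °C
Reagents that add atoms: tert-butyldimethylsilyl trifluoromethanesulfonate CC(C)(C)[Si](C)(C)OS(=O)(=O)C(F)(F)F
Why: Silylation of the hindered propargylic alcohol with the reactive silyl triflate and a non-nucleophilic base, with no stereocentre touched.

**Step 9**
Reactants: 15 ethyl (4S,5R)-4-[(tert-butyldimethylsilyl)oxy]-5-(dibenzylamino)hex-2-ynoate
Product: 17 (5S,6R)-5-[(tert-butyldimethylsilyl)oxy]-6-methylpiperidin-2-one, via amino ester 16 (not isolated)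
Conditions: H2 (3 bar), Pd(OH)2/C, EtOH, rt; filter; then EtOH, reflux
Reagents that add atoms: none
Why: Heterogeneous hydrogenation saturates the alkyne and cleaves both N-benzyl groups by hydrogenolysis, and the freed primary amine closes the piperidine ring by 6-exo-trig lactamisation onto the ethyl ester on warming, leaving C2 and C3 untouched.

**Step 10**
Reactants: 17 (5S,6R)-5-[(tert-butyldimethylsilyl)oxy]-6-methylpiperidin-2-one
Product: 18 tert-butyl (2R,3S)-3-[(tert-butyldimethylsilyl)oxy]-2-methyl-6-oxopiperidine-1-carboxylate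
Conditions: Boc2O, DMAP (cat.), MeCN, rt
Reagents that add atoms: di-tert-butyl dicarbonate CC(C)(C)OC(=O)OC(=O)OC(C)(C)C
Why: DMAP-catalysed N-acylation of the lactam activates its carbonyl for partial reduction and supplies the N-acyl group needed for the iminium chemistry.

**Step 11**
Reactants: 18 tert-butyl (2R,3S)-3-[(tert-butyldimethylsilyl)oxy]-2-methyl-6-oxopiperidine-1-carboxylate
Product: 19 tert-butyl (2R,3S)-3-[(tert-butyldimethylsilyl)oxy]-6-hydroxy-2-methylpiperidine-1-carboxylate (both C6 epimers)
Conditions: LiBHEt3, THF, −78 °C; H2O quench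
Reagents that add atoms: none
Why: Partial hydride reduction of the imide-like N-Boc lactam stops at the tetrahedral hemiaminal at −78 °C, and the new C6 centre is an inconsequential epimer mixture because it is ionised in the next step.

**Step 12**
Reactants: 19 tert-butyl (2R,3S)-3-[(tert-butyldimethylsilyl)oxy]-6-hydroxy-2-methylpiperidine-1-carboxylate; 20 allyltrimethylsilane
Product: 22 tert-butyl (2R,3S,6R)-6-allyl-3-[(tert-butyldimethylsilyl)oxy]-2-methylpiperidine-1-carboxylate, via N-acyliminium ion 21 (not isolated)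
Conditions: 20, BF3·OEt2, CH2Cl2, −78 °C
Reagents that add atoms: none
Why: Lewis-acid ionisation to the N-acyliminium ion and allylsilane addition (aza-Hosomi–Sakurai reaction), in which allylic 1,3-strain with the Boc group holds the C2 methyl pseudoaxial (and the C3 silyloxy group pseudoaxial on the opposite face), so that stereoelectronically favoured axial attack through a chair-like transition state should deliver the allyl group cis to the methyl group and set C6.

**Step 13**
Reactants: 22 tert-butyl (2R,3S,6R)-6-allyl-3-[(tert-butyldimethylsilyl)oxy]-2-methylpiperidine-1-carboxylate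
Product: 23 tert-butyl (2R,3S,6S)-3-[(tert-butyldimethylsilyl)oxy]-2-methyl-6-[3-(4,4,5,5-tetramethyl-1,3,2-dioxaborolan-2-yl)propyl]piperidine-1-carboxylate
Conditions: HBpin, [Ir(cod)Cl]2 (1.5 mol %), dppm (3 mol %), CH2Cl2, rt
Reagents that add atoms: pinacolborane CC1(C)OBOC1(C)C
Why: Iridium-catalysed hydroboration of the monosubstituted alkene is anti-Markovnikov and gives the primary alkylboronic ester at C3' without touching the carbamate or the silyl ether.

**Step 14**
Reactants: 8 (S)-12-[(tert-butyldimethylsilyl)oxy]tridecyl N,N-diisopropylcarbamate; 23 tert-butyl (2R,3S,6S)-3-[(tert-butyldimethylsilyl)oxy]-2-methyl-6-[3-(4,4,5,5-tetramethyl-1,3,2-dioxaborolan-2-yl)propyl]piperidine-1-carboxylate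
Product: 27 tert-butyl (2R,3S,6S)-3-[(tert-butyldimethylsilyl)oxy]-6-[(4S,15S)-15-[(tert-butyldimethylsilyl)oxy]-4-hydroxyhexadecyl]-2-methylpiperidine-1-carboxylate, via lithiated carbamate 24 (not isolated), via boronate complex 25 (not isolated), via secondary boronic ester 26 (not isolated)
Conditions: 8 (1.3 equiv), (+)-sparteine (1.3 equiv), s-BuLi (1.25 equiv), Et2O, −78 °C, 5 h; 23 (1.0 equiv), −78 °C, 1 h; MgBr2·OEt2, −78 °C → reflux, 16 h; then 2 M aq NaOH, 30% aq H2O2, THF, 0 °C → rt
Reagents that add atoms: hydrogen peroxide OO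
Why: s-BuLi complexed by (+)-sparteine removes the pro-R hydrogen next to the carbamate oxygen of 8 to give the configurationally stable (R)-lithiated carbamate 24, which adds to the boron of 23 with retention to give boronate complex 25; on warming with MgBr2·OEt2 the C3' methylene migrates from boron to C4' antiperiplanar to the departing carbamate (1,2-metallate rearrangement, inversion at C4') to give 26, and alkaline peroxide then replaces boron by hydroxyl with retention. The closest known reaction type is the lithiation–borylation homologation of primary alkyl pinacol boronic esters with sparteine-lithiated primary alkyl carbamates, a Matteson-type 1,2-metallate shift. No ring is closed in this step. The only new stereocentre, C4', is fixed by reagent control in the enantiotopic deprotonation and carried through three stereospecific events (retention, inversion, retention) to the 4'S alcohol, while the existing centres at C2, C3, C6 and C15' lie at least three bonds away and can neither override this nor be epimerised. The step needs chemoselectivity for boron over the Boc carbonyl, migration of the carbon group and not of a pinacol oxygen, and configurational stability of 24; these are secured by the high electrophilicity of the unhindered primary boronic ester at −78 °C, the hindered Boc group without N–H, the consumption of all s-BuLi by 8 before 23 is added, and the chelated, dipole-stabilised nature of the lithiated carbamate. Both united carbons (C4'–Li and C3'–B) are nucleophilic, so this union of like polarity is made possible by the carbamate, which first acidifies C4' and then leaves.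

**Step 15**
Reactants: 27 tert-butyl (2R,3S,6S)-3-[(tert-butyldimethylsilyl)oxy]-6-[(4S,15S)-15-[(tert-butyldimethylsilyl)oxy]-4-hydroxyhexadecyl]-2-methylpiperidine-1-carboxylate
Product: 28 (2R,3S,6S)-6-[(4S,15S)-4,15-dihydroxyhexadecyl]-2-methylpiperidin-3-ol
Conditions: HCl (1.25 M in MeOH), 0 °C → rt; then aq NaHCO3 to liberate the free base
Reagents that add atoms: none
Why: Acid-catalysed global deprotection (Boc cleavage and methanolysis of both silyl ethers) proceeds without touching any C–O or C–N stereocentre, since none is benzylic, allylic or tertiary.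

**Compound list**
1 | 10-bromodec-1-ene | C=CCCCCCCCCBr | starting material
2 | (S)-propylene oxide ((S)-2-methyloxirane) | C[C@H]1CO1 | starting material
3 | dec-9-en-1-ylmagnesium bromide | C=CCCCCCCCC[Mg]Br | intermediate (not isolated)
4 | (S)-tridec-12-en-2-ol | C[C@H](O)CCCCCCCCCC=C | intermediate
5 | (S)-tert-butyldimethyl(tridec-12-en-2-yloxy)silane | C[C@H](O[Si](C)(C)C(C)(C)C)CCCCCCCCCC=C | intermediate
6 | (S)-9-{12-[(tert-butyldimethylsilyl)oxy]tridecyl}-9-borabicyclo[3.3.1]nonane | C[C@H](O[Si](C)(C)C(C)(C)C)CCCCCCCCCCCB1C2CCCC1CCC2 | intermediate (not isolated)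
7 | (S)-12-[(tert-butyldimethylsilyl)oxy]tridecan-1-ol | C[C@H](O[Si](C)(C)C(C)(C)C)CCCCCCCCCCCO | intermediate
8 | (S)-12-[(tert-butyldimethylsilyl)oxy]tridecyl N,N-diisopropylcarbamate | C[C@H](O[Si](C)(C)C(C)(C)C)CCCCCCCCCCCOC(=O)N(C(C)C)C(C)C | intermediate
9 | D-alaninol ((R)-2-aminopropan-1-ol) | C[C@@H](N)CO | starting material
10 | (R)-2-(dibenzylamino)propan-1-ol | C[C@@H](N(Cc1ccccc1)Cc1ccccc1)CO | intermediate
11 | (R)-2-(dibenzylamino)propanal | C[C@@H](N(Cc1ccccc1)Cc1ccccc1)C=O | intermediate
12 | ethyl propiolate | C#CC(=O)OCC | starting material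
13 | ethyl 3-lithiopropiolate | [Li]C#CC(=O)OCC | intermediate (not isolated)
14 | ethyl (4S,5R)-5-(dibenzylamino)-4-hydroxyhex-2-ynoate | CCOC(=O)C#C[C@H](O)[C@@H](C)N(Cc1ccccc1)Cc1ccccc1 | intermediate
15 | ethyl (4S,5R)-4-[(tert-butyldimethylsilyl)oxy]-5-(dibenzylamino)hex-2-ynoate | CCOC(=O)C#C[C@H](O[Si](C)(C)C(C)(C)C)[C@@H](C)N(Cc1ccccc1)Cc1ccccc1 | intermediate
16 | ethyl (4S,5R)-5-amino-4-[(tert-butyldimethylsilyl)oxy]hexanoate | CCOC(=O)CC[C@H](O[Si](C)(C)C(C)(C)C)[C@@H](C)N | intermediate (not isolated)
17 | (5S,6R)-5-[(tert-butyldimethylsilyl)oxy]-6-methylpiperidin-2-one | O=C1CC[C@H](O[Si](C)(C)C(C)(C)C)[C@@H](C)N1 | intermediate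
18 | tert-butyl (2R,3S)-3-[(tert-butyldimethylsilyl)oxy]-2-methyl-6-oxopiperidine-1-carboxylate | O=C1CC[C@H](O[Si](C)(C)C(C)(C)C)[C@@H](C)N1C(=O)OC(C)(C)C | intermediate
19 | tert-butyl (2R,3S)-3-[(tert-butyldimethylsilyl)oxy]-6-hydroxy-2-methylpiperidine-1-carboxylate (both C6 epimers) | OC1CC[C@H](O[Si](C)(C)C(C)(C)C)[C@@H](C)N1C(=O)OC(C)(C)C | intermediate
20 | allyltrimethylsilane | C=CC[Si](C)(C)C | starting material
21 | (2R,3S)-1-(tert-butoxycarbonyl)-3-[(tert-butyldimethylsilyl)oxy]-2-methyl-2,3,4,5-tetrahydropyridin-1-ium (N-acyliminium ion) | C1C[C@H](O[Si](C)(C)C(C)(C)C)[C@@H](C)[N+](C(=O)OC(C)(C)C)=C1 | intermediate (not isolated)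
22 | tert-butyl (2R,3S,6R)-6-allyl-3-[(tert-butyldimethylsilyl)oxy]-2-methylpiperidine-1-carboxylate | C=CC[C@H]1CC[C@H](O[Si](C)(C)C(C)(C)C)[C@@H](C)N1C(=O)OC(C)(C)C | intermediate
23 | tert-butyl (2R,3S,6S)-3-[(tert-butyldimethylsilyl)oxy]-2-methyl-6-[3-(4,4,5,5-tetramethyl-1,3,2-dioxaborolan-2-yl)propyl]piperidine-1-carboxylate | CC1(C)OB(CCC[C@H]2CC[C@H](O[Si](C)(C)C(C)(C)C)[C@@H](C)N2C(=O)OC(C)(C)C)OC1(C)C | intermediate
24 | (1R,12S)-12-[(tert-butyldimethylsilyl)oxy]-1-lithiotridecyl N,N-diisopropylcarbamate (as its (+)-sparteine complex) | C[C@H](O[Si](C)(C)C(C)(C)C)CCCCCCCCCC[C@H](OC(=O)N(C(C)C)C(C)C)[Li] | intermediate (not isolated)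
25 | lithium boronate complex of 24 with 23 (C4' R, carbamate still attached) | [Li+].C[C@H](O[Si](C)(C)C(C)(C)C)CCCCCCCCCC[C@H](OC(=O)N(C(C)C)C(C)C)[B-]1(CCC[C@H]2CC[C@H](O[Si](C)(C)C(C)(C)C)[C@@H](C)N2C(=O)OC(C)(C)C)OC(C)(C)C(C)(C)O1 | intermediate (not isolated)
26 | tert-butyl (2R,3S,6S)-3-[(tert-butyldimethylsilyl)oxy]-6-[(4S,15S)-15-[(tert-butyldimethylsilyl)oxy]-4-(4,4,5,5-tetramethyl-1,3,2-dioxaborolan-2-yl)hexadecyl]-2-methylpiperidine-1-carboxylate | C[C@H](O[Si](C)(C)C(C)(C)C)CCCCCCCCCC[C@H](B1OC(C)(C)C(C)(C)O1)CCC[C@H]1CC[C@H](O[Si](C)(C)C(C)(C)C)[C@@H](C)N1C(=O)OC(C)(C)C | intermediate (not isolated)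
27 | tert-butyl (2R,3S,6S)-3-[(tert-butyldimethylsilyl)oxy]-6-[(4S,15S)-15-[(tert-butyldimethylsilyl)oxy]-4-hydroxyhexadecyl]-2-methylpiperidine-1-carboxylate | C[C@H](O[Si](C)(C)C(C)(C)C)CCCCCCCCCC[C@H](O)CCC[C@H]1CC[C@H](O[Si](C)(C)C(C)(C)C)[C@@H](C)N1C(=O)OC(C)(C)C | intermediate
28 | (2R,3S,6S)-6-[(4S,15S)-4,15-dihydroxyhexadecyl]-2-methylpiperidin-3-ol | C[C@H](O)CCCCCCCCCC[C@H](O)CCC[C@H]1CC[C@H](O)[C@@H](C)N1 | target

**Step count**
Total step count: 15. Longest linear sequence: 11 steps (steps 5 to 15, from D-alaninol).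

**Steps most likely to fail**

Step 14 (key step). The process at risk is a sluggish or incomplete 1,2-migration of the crowded boronate (with reversion to its components on warming), competing addition of the lithiated carbamate to the Boc carbonyl, or erosion of the enantiotopic selection if the organolithium warms before it is trapped. The fallback sets out from 7 and 22 and comes back at 27; it makes the same C3'–C4' bond by catalytic asymmetric addition of a functionalised dialkylzinc to an aldehyde. Alcohol 7 would be oxidised with Dess–Martin periodinane in CH2Cl2 to (S)-12-[(tert-butyldimethylsilyl)oxy]tridecanal F1. Alkene 22 would be hydroborated with Et2BH to tert-butyl (2R,3S,6S)-3-[(tert-butyldimethylsilyl)oxy]-6-[3-(diethylboranyl)propyl]-2-methylpiperidine-1-carboxylate F2. Boron–zinc exchange with Et2Zn, followed by removal of BEt3 and excess Et2Zn in vacuo, would give bis{3-[(2R,5S,6R)-1-(tert-butoxycarbonyl)-5-[(tert-butyldimethylsilyl)oxy]-6-methylpiperidin-2-yl]propyl}zinc F3. Addition of F3 to F1 in toluene with Ti(OiPr)4 and a catalytic amount of (1S,2S)-N,N'-bis(trifluoromethanesulfonyl)cyclohexane-1,2-diamine should give 27 directly. This ligand enantiomer is the one expected, from the usual sense of induction of this catalyst class, to give the 4'S carbinol. Only one alkyl group of F3 is transferred.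

Step 12. The process at risk is poor facial selectivity in the attack of the allylsilane on the N-acyliminium ion (loss of 2,6-cis control), or Lewis-acid cleavage of the Boc or silyl group. The fallback sets out from 18 and comes back at 23; it sets C6 by delivering hydrogen instead of carbon to an endocyclic imine, which is the classical way to 2,6-cis piperidines. Benzyl 3-bromopropyl ether and Mg would give 3-(benzyloxy)propylmagnesium bromide F4. Its addition to 18 in THF at −78 °C would open the N-Boc lactam to tert-butyl [(2R,3S)-9-(benzyloxy)-3-[(tert-butyldimethylsilyl)oxy]-6-oxononan-2-yl]carbamate F5. Selective Boc removal (TMSOTf, 2,6-lutidine; then MeOH) and spontaneous condensation would give (2R,3S)-6-[3-(benzyloxy)propyl]-3-[(tert-butyldimethylsilyl)oxy]-2-methyl-2,3,4,5-tetrahydropyridine F6. Hydrogenation (H2, Pd(OH)2/C, EtOH) should reduce the C=N bond to the all-equatorial 2,6-cis piperidine and cleave the benzyl ether, giving 3-[(2S,5S,6R)-5-[(tert-butyldimethylsilyl)oxy]-6-methylpiperidin-2-yl]propan-1-ol F7. Boc2O would give tert-butyl (2R,3S,6S)-3-[(tert-butyldimethylsilyl)oxy]-6-(3-hydroxypropyl)-2-methylpiperidine-1-carboxylate F8. Iodination (I2, PPh3, imidazole) would give tert-butyl (2R,3S,6R)-3-[(tert-butyldimethylsilyl)oxy]-6-(3-iodopropyl)-2-methylpiperidine-1-carboxylate F9. Copper-catalysed borylation (B2pin2, CuI, PPh3, LiOMe, DMF) would then give 23.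

Step 7. The process at risk is insufficient Felkin–Anh facial selectivity (a chelated transition state competing), which would give the C3 epimer. The fallback sets out from 14 as the epimer mixture and comes back at 14; it resets the carbinol centre under reagent control. Oxidation of the mixture with Dess–Martin periodinane would give ethyl (R)-5-(dibenzylamino)-4-oxohex-2-ynoate F10. Midland reduction with (R)-B-isopinocampheyl-9-borabicyclo[3.3.1]nonane (from (+)-α-pinene), in which the alkynyl group plays the small substituent, would be expected to return 14 as the 4S alcohol. This fallback does not repair racemisation of aldehyde 11, which must be avoided by using it immediately.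

**Further compounds**
F1 | step 14 | (S)-12-[(tert-butyldimethylsilyl)oxy]tridecanal | C[C@H](O[Si](C)(C)C(C)(C)C)CCCCCCCCCCC=O
F2 | step 14 | tert-butyl (2R,3S,6S)-3-[(tert-butyldimethylsilyl)oxy]-6-[3-(diethylboranyl)propyl]-2-methylpiperidine-1-carboxylate | CCB(CC)CCC[C@H]1CC[C@H](O[Si](C)(C)C(C)(C)C)[C@@H](C)N1C(=O)OC(C)(C)C
F3 | step 14 | bis{3-[(2R,5S,6R)-1-(tert-butoxycarbonyl)-5-[(tert-butyldimethylsilyl)oxy]-6-methylpiperidin-2-yl]propyl}zinc | [Zn](CCC[C@H]1CC[C@H](O[Si](C)(C)C(C)(C)C)[C@@H](C)N1C(=O)OC(C)(C)C)CCC[C@H]1CC[C@H](O[Si](C)(C)C(C)(C)C)[C@@H](C)N1C(=O)OC(C)(C)C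
F4 | step 12 | 3-(benzyloxy)propylmagnesium bromide | Br[Mg]CCCOCc1ccccc1
F5 | step 12 | tert-butyl [(2R,3S)-9-(benzyloxy)-3-[(tert-butyldimethylsilyl)oxy]-6-oxononan-2-yl]carbamate | C[C@@H](NC(=O)OC(C)(C)C)[C@@H](O[Si](C)(C)C(C)(C)C)CCC(=O)CCCOCc1ccccc1
F6 | step 12 | (2R,3S)-6-[3-(benzyloxy)propyl]-3-[(tert-butyldimethylsilyl)oxy]-2-methyl-2,3,4,5-tetrahydropyridine | C[C@H]1N=C(CCCOCc2ccccc2)CC[C@@H]1O[Si](C)(C)C(C)(C)C
F7 | step 12 | 3-[(2S,5S,6R)-5-[(tert-butyldimethylsilyl)oxy]-6-methylpiperidin-2-yl]propan-1-ol | OCCC[C@H]1CC[C@H](O[Si](C)(C)C(C)(C)C)[C@@H](C)N1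
F8 | step 12 | tert-butyl (2R,3S,6S)-3-[(tert-butyldimethylsilyl)oxy]-6-(3-hydroxypropyl)-2-methylpiperidine-1-carboxylate | OCCC[C@H]1CC[C@H](O[Si](C)(C)C(C)(C)C)[C@@H](C)N1C(=O)OC(C)(C)C
F9 | step 12 | tert-butyl (2R,3S,6R)-3-[(tert-butyldimethylsilyl)oxy]-6-(3-iodopropyl)-2-methylpiperidine-1-carboxylate | ICCC[C@H]1CC[C@H](O[Si](C)(C)C(C)(C)C)[C@@H](C)N1C(=O)OC(C)(C)C
F10 | step 7 | ethyl (R)-5-(dibenzylamino)-4-oxohex-2-ynoate | CCOC(=O)C#CC(=O)[C@@H](C)N(Cc1ccccc1)Cc1ccccc1
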